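## Analysis of the target

Target 13 is 7-hydroxy-5-methoxy-8-[(2R)-1-methylpiperidin-2-yl]-2-phenyl-4H-chromen-4-one. It is a flavone: a benzopyranone (rings A and C) with phenyl ring B at C2, a methyl ether on O5, a free hydroxyl at C7 and, on C8 between O7 and the ring oxygen O1, an N-methylpiperidine joined through its C2'. The only stereocentre is C2' (R). It is benzylic and bonded to nitrogen, and with no second stereocentre to relay from it must be set by a chiral catalyst or reagent. The ortho-hydroxybenzylamine unit is the delicate part: under acid or heat the C2'–N bond can ionise through an ortho-quinone methide and re-close, which would racemise C2'. In addition, the pyranone ring opens in hot aqueous base, and the O5 methyl ether, peri to the carbonyl, is the ether that Lewis acids cleave first. The synthesis is hard because the two ring A oxygens must be told apart against their natural reactivity (in a 5,7-diol the 7-hydroxyl alkylates first, yet here O5 carries the methyl), and because the crowded C8 must receive a chiral, basic ring. The strategy rests on C5: it is the only ring A carbon peri to the C4 carbonyl, so its C–H bond is the one bond a metal held on the carbonyl oxygen can reach. O5 can therefore be added last to a flavone that owns only O7, and the piperidine can be carried as a flat pyridine through every acidic and oxidising step, so that C2' is created only in the second-to-last step.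

## Retrosynthetic reasoning

13 from 11. The acyl–O7 bond is cut first: 13 is drawn back, through phenolate 12, to its pivalate 11. O7 must stay masked until the end because it would otherwise be methylated together with O5. An ester is chosen because it leaves by transesterification in cold, mildly basic medium, where neither the ortho-hydroxybenzylamine (which racemises under acid) nor the pyranone is at risk.

11 from 9. The piperidine of 11 is traced, through hydroiodide 10, to the N-methylpyridinium ring of 9. Only C–H bonds at C2'–C6' are removed, no skeletal bond. This is the one place where the stereocentre is made, and it is placed late on purpose: a pyridine is achiral and inert to the acid and oxidant used earlier. The N-methyl group that the target needs is also the activating group that makes the heteroarene reducible and keeps the product, formed as its ammonium salt, off the catalyst. The forward reaction has to reduce the ring with one face of the C2' iminium preferred and leave the C2=C3 bond of the pyranone alone.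

9 from 7. Both heteroatom–methyl bonds of 9, O5–CH3 and N–CH3, are cut together, leading through the neutral ether 8 to phenol 7. Both call for the same electrophile, so one operation serves; O7 cannot compete because it is acylated. The forward step must alkylate a phenol that is hydrogen-bonded to the C4 carbonyl without loosening the pivalate.

7 from 5. The key cut is the C5–O bond of 7, leading through trifluoroacetate 6 to the C5–H compound 5. Cutting here, and not at O7 or C8, removes the differentiation problem: the two oxygens are never present as a pair of free hydroxyls. The forward reaction has to oxidise one of twelve sp2 C–H bonds in the presence of a basic nitrogen and an aryl ester. Carbonyl-directed catalysis by divalent ruthenium can do this because only C5–H lies within reach of a metal bound at the C4 oxygen.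

5 from 3 and 4. The biaryl bond C8–C2' is cut next, giving aryl iodide 3 and organozinc 4. The cut is made at the bond to a ready-made pyridine, not inside rings A and C, so that the whole flavone can be bought as 1. Zinc is the metal of choice because 2-pyridylboron reagents tend to protodeboronate before they couple, and an organozinc halide tolerates the ester and the enone. The coupling has to form a bond at a carbon with two ortho substituents.

3 from 2. The ester bond at O7 is cut, giving phenol 2. The forward acylation removes the acidic proton before the organozinc step and lowers the electron density of ring A for the later oxidation.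

2 from 1. The C8–I bond is cut, giving commercial 1. Electrophilic substitution of 1 is expected at C8, between O7 and O1. This regiochemistry is cleanest while C5 is still unoxygenated, a second reason for adding O5 late: with an oxygen at C5, C6 would be flanked by two oxygens just as C8 is.

## Alternatives that were turned down

Alternative 1: The disconnection is the N1'–C2' bond of the piperidine, on a phloroglucinol-derived arene that does not yet carry rings B and C.
- Key step: a chiral phosphoric acid would give A1, methyl (R)-2-(2,6-dihydroxy-4-methoxyphenyl)piperidine-1-carboxylate, from the E/Z mixture of styrene carbamate A2, methyl N-[5-(2,6-dihydroxy-4-methoxyphenyl)pent-4-en-1-yl]carbamate. The acid protonates either alkene isomer to one ortho-quinone methide held in a chiral ion pair, and the carbamate nitrogen adds to the exocyclic carbon and closes the ring.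
- For it: the alkene geometry does not matter, the two hydroxyls flanking the side chain are equivalent, and ring and stereocentre arise in one step from a well-organised hydrogen-bonded intermediate. On predictability of the stereo-defining event it is at least as good as the hydrogenation of the hindered pyridinium 9.
- Against it: the electron-rich ring that makes the quinone methide easy to form also makes the benzylic C–N bond of A1 easy to ionise again. Everything that follows acts on that labile centre: reduction of the carbamate to N-methyl, C-acylation of the arene, aroylation and acid cyclodehydration to build rings C and B. The carbamate reduction must also precede the ketone. With about four steps to A2 the count is near eleven.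
- Comparison: the chosen route is about four steps shorter and builds no ring on a chiral intermediate. After the stereocentre is formed it meets only mild base, on a ring made less electron-rich by the pyranone carbonyl.

Alternative 2: The disconnection is the C2'–C3' bond, with the nitrogen and the future O1 tied together in a cyclic sulfamidate.
- Key step: [RhCl(C2H4)2]2 with a chiral diene would transfer the allyl group of an allyltrifluoroborate salt to the C=N carbon of a benzoxathiazine dioxide. This gives A3, (R)-4-allyl-5-(benzyloxy)-7-methoxy-3,4-dihydro-1,2,3-benzoxathiazine 2,2-dioxide; no ring of the target closes.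
- For it: a cyclic aldimine of fixed geometry on a rigid diene–rhodium complex is one of the most dependable routes to an α-branched benzylic amine. On certainty of the absolute configuration this alternative is stronger than the chosen route. The tether also distinguishes the two oxygens ortho to the side chain.
- Against it: the step delivers three of the five ring carbons and no ring. N-allylation, ring-closing metathesis, alkene hydrogenation, sulfamidate cleavage and N-methylation are needed for the piperidine alone. Rings C and B must then be built and the benzyl ether removed, about fourteen steps from a salicylaldehyde. The imine carbon sits next to the benzyloxy group, which should slow the addition, and the late ring construction meets the racemisation risk of alternative 1.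
- Comparison: the chosen route has half the steps and buys the flavone ready-made. What it gives up is the near-certainty of the stereochemical step.

Alternative 3: Nothing in the skeleton is disconnected; a racemic amine is accepted and the C2'–H bond is re-formed until one enantiomer is left.
- Key step: the product would be A4, (R)-2-(2,6-dihydroxy-4-methoxyphenyl)-1-methylpiperidine, from its racemate A5. An engineered monoamine oxidase dehydrogenates only the (S)-amine to the 2-aryl iminium ion, an amine–borane reduces the iminium back without selectivity, and repeated cycles drive the mixture to A4.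
- For it: A5 should be available in one or two steps by Mannich-type arylation of a cyclic iminium ion. The deracemisation can in principle convert all the material, and an enzyme that accepts its substrate usually gives higher optical purity than a hydrogenation catalyst. On brevity up to the chiral amine and on optical purity it beats the chosen route.
- Against it: whether the active site accepts a tertiary amine whose aryl group is hydroxylated at both ortho positions cannot be argued from structure and would need enzyme screening. The iminium ion is conjugated to a trioxygenated ring and is exposed to air, peroxide and borane in water. Rings C and B must still be built on A4 afterwards, three or four acid or base steps on the centre just purified.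
- Comparison: the chosen route puts its uncertainty in small-molecule catalysis that can be reasoned about, and forms the stereocentre when the ring system is complete.

Key step: step 4

Assumption: 1 and a THF solution of 4 are bought; in step 6 the hand of the ligand that gives (R)-11 is fixed by a first run.

Step 1
Reactants: 1 7-hydroxy-2-phenyl-4H-chromen-4-one (7-hydroxyflavone)
Product: 2 7-hydroxy-8-iodo-2-phenyl-4H-chromen-4-one
Conditions: NIS (1.05 equiv), DMF, 0 °C to rt, dark
Reagents that add atoms: N-iodosuccinimide, O=C1CCC(=O)N1I
Why: Electrophilic aromatic iodination of a phenol; C8 is ortho to both the 7-hydroxyl and O1 and lies on the C7–C8 bond of higher double-bond character (like C1 of 2-naphthol), the position where 7-hydroxychromones, -flavones and -coumarins take electrophiles, so one equivalent of NIS should iodinate C8 and leave C6 and C3 alone.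

Step 2
Reactants: 2 7-hydroxy-8-iodo-2-phenyl-4H-chromen-4-one
Product: 3 8-iodo-4-oxo-2-phenyl-4H-chromen-7-yl pivalate (2,2-dimethylpropanoate)
Conditions: t-BuCOCl (1.3 equiv), Et3N (2 equiv), DMAP (0.1 equiv), CH2Cl2, 0 °C to rt
Reagents that add atoms: pivaloyl chloride, CC(C)(C)C(Cl)=O
Why: DMAP-catalysed O-acylation of the phenol; the pivalate removes the acidic proton before the organozinc step, lowers the electron density of ring A for the later oxidation, and is bulky enough to resist acyl transfer to a neighbouring pyridine nitrogen.

Step 3
Reactants: 3 8-iodo-4-oxo-2-phenyl-4H-chromen-7-yl pivalate; 4 2-pyridylzinc bromide (0.5 M in THF, 1.5 equiv)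
Product: 5 4-oxo-2-phenyl-8-(pyridin-2-yl)-4H-chromen-7-yl pivalate
Conditions: Pd2(dba)3 (2 mol%), XPhos (8 mol%), THF, 60 °C
Reagents that add atoms: none
Why: Negishi coupling: zerovalent palladium inserts into the C8–I bond, the pyridyl group moves from zinc to palladium and reductive elimination forms C8–C2'. Zinc is used because 2-pyridylboron reagents protodeboronate, the bulky biarylphosphine speeds reductive elimination at the doubly ortho-substituted carbon, and the ester and the pyranone are inert to an organozinc halide.

Step 4
Reactants: 5 4-oxo-2-phenyl-8-(pyridin-2-yl)-4H-chromen-7-yl pivalate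
Product: 7 5-hydroxy-4-oxo-2-phenyl-8-(pyridin-2-yl)-4H-chromen-7-yl pivalate, via C5 trifluoroacetate 6 (not isolated)
Conditions: [RuCl2(p-cymene)]2 (5 mol%), PhI(OCOCF3)2 (2 equiv), CF3CO2H/(CF3CO)2O (3:1), 80 °C; then aq. NaHCO3, EtOAc, rt
Reagents that add atoms: bis(trifluoroacetoxy)iodobenzene, FC(F)(F)C(=O)OI(OC(=O)C(F)(F)F)c1ccccc1
Why: This is carbonyl-directed C–H oxygenation by divalent ruthenium with a hypervalent iodine oxidant, a known reaction type for aryl ketones, chromones and flavones. In CF3CO2H the chloride dimer gives a cationic ruthenium trifluoroacetate that binds the Lewis-basic pyranone oxygen at C4 and cleaves the peri C5–H bond by carboxylate-assisted metalation, forming a five-membered ruthenacycle (Ru–O=C4–C4a–C5). PhI(OCOCF3)2 oxidises this to a tetravalent ruthenium aryl trifluoroacetate, and C–O reductive elimination gives aryl trifluoroacetate 6 and returns divalent ruthenium. No ring of the product is closed and no stereocentre is formed. The selectivity needed is C5 over C6, C3 and ring B: from the C4 oxygen only C5–H can be reached (C3 would need a four-membered metallacycle; C6 and ring B are out of range), and the pivalate carbonyl, which could reach C6 through a six-membered metallacycle, is a much weaker donor than the pyranone oxygen. The pyridine is protonated by the solvent, so it does not bind ruthenium, and it has no ortho C–H on ring A because C7 and C8a are substituted. The pyridinium and the 7-pivalate make ring A too electron-poor for uncatalysed oxidation by the iodane, and (CF3CO)2O keeps the new oxygen masked as the trifluoroacetate so that 6 is not oxidised further. Aqueous NaHCO3 then hydrolyses the trifluoroacetate to the hydrogen-bonded phenol 7 and leaves the hindered pivalate in place.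

Step 5
Reactants: 7 5-hydroxy-4-oxo-2-phenyl-8-(pyridin-2-yl)-4H-chromen-7-yl pivalate
Product: 9 2-[7-(2,2-dimethylpropanoyloxy)-5-methoxy-4-oxo-2-phenyl-4H-chromen-8-yl]-1-methylpyridin-1-ium iodide, via 5-O-methyl ether 8 (not isolated)
Conditions: MeI (10 equiv), K2CO3 (1.5 equiv), dry acetone, 50 °C, sealed vessel
Reagents that add atoms: iodomethane, CI
Why: Base-mediated O-methylation of the chelated 5-hydroxyl (Williamson type) gives 8, and the Menshutkin reaction of its pyridine nitrogen with the excess MeI gives 9 with iodide as counter-ion. O7 cannot be methylated because it is acylated, and the hindered pivalate should withstand anhydrous K2CO3.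

Step 6
Reactants: 9 2-[7-(2,2-dimethylpropanoyloxy)-5-methoxy-4-oxo-2-phenyl-4H-chromen-8-yl]-1-methylpyridin-1-ium iodide
Product: 11 5-methoxy-8-[(2R)-1-methylpiperidin-2-yl]-4-oxo-2-phenyl-4H-chromen-7-yl pivalate, via piperidinium hydroiodide 10 (not isolated)
Conditions: [Ir(cod)Cl]2 (1 mol%), SynPhos (2.2 mol%) of the handedness that delivers the (R)-amine, H2 (40 bar), toluene/CH2Cl2 (1:1), 30 °C; then aq. NaHCO3
Reagents that add atoms: none
Why: Iridium-catalysed asymmetric hydrogenation of a 2-aryl N-alkylpyridinium halide: quaternisation lowers the aromatic stabilisation, and the amine is released as hydroiodide 10, so it cannot poison the catalyst. Hydride transfers from the iridium hydride reduce the ring stepwise, and the stereocentre is set when hydride is delivered to C2' of the cyclic iminium ion, the face being chosen by the C2-symmetric bisphosphine. The neutral, electron-rich C2=C3 bond of the pyranone and the ester are not hydride acceptors under these conditions, and NaHCO3 frees amine 11.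

Step 7
Reactants: 11 5-methoxy-8-[(2R)-1-methylpiperidin-2-yl]-4-oxo-2-phenyl-4H-chromen-7-yl pivalate
Product: 13 7-hydroxy-5-methoxy-8-[(2R)-1-methylpiperidin-2-yl]-2-phenyl-4H-chromen-4-one (the target), via sodium phenolate 12 (not isolated)
Conditions: NaOMe (1.5 equiv), MeOH, 0 °C to rt; then AcOH (1.5 equiv)
Reagents that add atoms: none
Why: Transesterification of an aryl ester by methoxide (the phenolate is a good leaving group), then protonation of phenolate 12 by AcOH. Cold methoxide does not open the pyranone ring, and under base the C2'–N bond cannot ionise because the amine is not protonated, so the stereocentre is untouched.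

Compound list

1 | 7-hydroxy-2-phenyl-4H-chromen-4-one (7-hydroxyflavone) | Oc1ccc2c(=O)cc(-c3ccccc3)oc2c1 | starting material
2 | 7-hydroxy-8-iodo-2-phenyl-4H-chromen-4-one | Oc1ccc2c(=O)cc(-c3ccccc3)oc2c1I | intermediate
3 | 8-iodo-4-oxo-2-phenyl-4H-chromen-7-yl pivalate | CC(C)(C)C(=O)Oc1ccc2c(=O)cc(-c3ccccc3)oc2c1I | intermediate
4 | 2-pyridylzinc bromide | Br[Zn]c1ccccn1 | starting material
5 | 4-oxo-2-phenyl-8-(pyridin-2-yl)-4H-chromen-7-yl pivalate | CC(C)(C)C(=O)Oc1ccc2c(=O)cc(-c3ccccc3)oc2c1-c4ccccn4 | intermediate
6 | 4-oxo-2-phenyl-8-(pyridin-2-yl)-5-(trifluoroacetoxy)-4H-chromen-7-yl pivalate | CC(C)(C)C(=O)Oc1cc(OC(=O)C(F)(F)F)c2c(=O)cc(-c3ccccc3)oc2c1-c4ccccn4 | intermediate (not isolated)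
7 | 5-hydroxy-4-oxo-2-phenyl-8-(pyridin-2-yl)-4H-chromen-7-yl pivalate | CC(C)(C)C(=O)Oc1cc(O)c2c(=O)cc(-c3ccccc3)oc2c1-c4ccccn4 | intermediate
8 | 5-methoxy-4-oxo-2-phenyl-8-(pyridin-2-yl)-4H-chromen-7-yl pivalate | CC(C)(C)C(=O)Oc1cc(OC)c2c(=O)cc(-c3ccccc3)oc2c1-c4ccccn4 | intermediate (not isolated)
9 | 2-[7-(2,2-dimethylpropanoyloxy)-5-methoxy-4-oxo-2-phenyl-4H-chromen-8-yl]-1-methylpyridin-1-ium iodide | CC(C)(C)C(=O)Oc1cc(OC)c2c(=O)cc(-c3ccccc3)oc2c1-c4cccc[n+]4C.[I-] | intermediate
10 | (2R)-2-[7-(2,2-dimethylpropanoyloxy)-5-methoxy-4-oxo-2-phenyl-4H-chromen-8-yl]-1-methylpiperidin-1-ium iodide | CC(C)(C)C(=O)Oc1cc(OC)c2c(=O)cc(-c3ccccc3)oc2c1[C@H]4CCCC[NH+]4C.[I-] | intermediate (not isolated)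
11 | 5-methoxy-8-[(2R)-1-methylpiperidin-2-yl]-4-oxo-2-phenyl-4H-chromen-7-yl pivalate | CC(C)(C)C(=O)Oc1cc(OC)c2c(=O)cc(-c3ccccc3)oc2c1[C@H]4CCCCN4C | intermediate
12 | sodium 5-methoxy-8-[(2R)-1-methylpiperidin-2-yl]-4-oxo-2-phenyl-4H-chromen-7-olate | COc1cc([O-])c([C@H]2CCCCN2C)c2oc(-c3ccccc3)cc(=O)c12.[Na+] | intermediate (not isolated)
13 | 7-hydroxy-5-methoxy-8-[(2R)-1-methylpiperidin-2-yl]-2-phenyl-4H-chromen-4-one | COc1cc(O)c([C@H]2CCCCN2C)c2oc(-c3ccccc3)cc(=O)c12 | target

Total step count: 7. Longest linear sequence: 7 steps (1 to 13; 4 is bought).

Least certain steps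

Step 4 (key step). The most likely failure is slow C–H metalation, because ring A carries a pyridinium para to C5 and an ester and is therefore electron-poor. Decomposition of the iodane, or acidolysis of the pivalate followed by oxidation of the freed phenol, could then overtake the hydroxylation. Misdirection to C6 by the pivalate carbonyl is a lesser concern. The fallback sets out from 3 and returns at 8: the hydroxylation is moved ahead of the biaryl coupling, so the ruthenium step sees a substrate without nitrogen, close to the simple 7-substituted flavones for which the reaction type is established. Iodide 3 under the conditions of step 4 should give 8-iodo-4-oxo-2-phenyl-5-(trifluoroacetoxy)-4H-chromen-7-yl pivalate F1 and, after bicarbonate work-up, 5-hydroxy-8-iodo-4-oxo-2-phenyl-4H-chromen-7-yl pivalate F2. MeI and K2CO3 in acetone give 8-iodo-5-methoxy-4-oxo-2-phenyl-4H-chromen-7-yl pivalate F3. Negishi coupling of F3 with 4 as in step 3 gives 8, which is then isolated and quaternised with MeI without base to reach 9.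

Step 6. The most likely failure is poor facial selectivity in the hydride transfer to the C2' iminium ion. The aryl group is twisted out of plane by its two ortho oxygen substituents, and the N-substituent is methyl, not the benzyl group for which this catalyst class is best established. Incomplete reduction is the second concern. The fallback sets out from 9 and returns at 11: stereocontrol is given up in the reduction and recovered by resolution. Hydrogenation of 9 over PtO2 (H2, 3 bar, MeOH, rt) should give racemic 2-[7-(2,2-dimethylpropanoyloxy)-5-methoxy-4-oxo-2-phenyl-4H-chromen-8-yl]-1-methylpiperidin-1-ium iodide F4 and, after NaHCO3, racemic 5-methoxy-8-(1-methylpiperidin-2-yl)-4-oxo-2-phenyl-4H-chromen-7-yl pivalate F5. Preparative chromatography on a chiral stationary phase separates 11 from its enantiomer, 5-methoxy-8-[(2S)-1-methylpiperidin-2-yl]-4-oxo-2-phenyl-4H-chromen-7-yl pivalate F6, which is discarded.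

Step 5. The most likely failure is loss of the pivalate once the neighbouring nitrogen is quaternised, because the aryloxide then becomes a better leaving group; the freed O7 would be methylated. Incomplete methylation of the chelated hydroxyl is the second concern. The fallback sets out from 7 and returns at 13: O7 is moved to a base-stable benzyl ether before any methylation.
- NaOMe in MeOH cleaves the pivalate of 7 to 5,7-dihydroxy-2-phenyl-8-(pyridin-2-yl)-4H-chromen-4-one F7.
- One equivalent of BnBr with K2CO3 in acetone alkylates the more acidic, non-chelated 7-hydroxyl to 7-(benzyloxy)-5-hydroxy-2-phenyl-8-(pyridin-2-yl)-4H-chromen-4-one F8.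
- MeI and K2CO3 then give 2-[7-(benzyloxy)-5-methoxy-4-oxo-2-phenyl-4H-chromen-8-yl]-1-methylpyridin-1-ium iodide F9.
- Hydrogenation as in step 6 gives (2R)-2-[7-(benzyloxy)-5-methoxy-4-oxo-2-phenyl-4H-chromen-8-yl]-1-methylpiperidin-1-ium iodide F10 and, after NaHCO3, 7-(benzyloxy)-5-methoxy-8-[(2R)-1-methylpiperidin-2-yl]-2-phenyl-4H-chromen-4-one F11.
- Hydrogenolysis (H2, 1 bar, Pd/C (palladium metal on carbon), EtOAc/MeOH) removes the benzyl group and gives 13.

Step 3. The most likely failure is slow transmetalation and reductive elimination at C8, which carries two ortho substituents, so that protodeiodination of 3 or homocoupling of 4 takes over. The fallback sets out from 4 and returns at 5: the biaryl bond is made on a simple arene and ring C is built afterwards, which also bypasses steps 1 and 2.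
- Negishi coupling of 4 with commercial 2-iodo-1,3-dimethoxybenzene gives 2-(2,6-dimethoxyphenyl)pyridine F12.
- BBr3 in CH2Cl2 gives 2-(pyridin-2-yl)benzene-1,3-diol F13.
- Friedel–Crafts C-acetylation with AcOH and BF3·OEt2 at 90 °C gives 1-[2,4-dihydroxy-3-(pyridin-2-yl)phenyl]ethan-1-one F14.
- The trianion made with LiN(SiMe3)2 in THF is C-benzoylated with PhCOCl to 1-[2,4-dihydroxy-3-(pyridin-2-yl)phenyl]-3-phenylpropane-1,3-dione F15.
- H2SO4 in AcOH at 100 °C closes the pyranone to 7-hydroxy-2-phenyl-8-(pyridin-2-yl)-4H-chromen-4-one F16, and pivaloylation as in step 2 gives 5.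

Further compounds

F1 | step 4 | 8-iodo-4-oxo-2-phenyl-5-(trifluoroacetoxy)-4H-chromen-7-yl pivalate | CC(C)(C)C(=O)Oc1cc(OC(=O)C(F)(F)F)c2c(=O)cc(-c3ccccc3)oc2c1I
F2 | step 4 | 5-hydroxy-8-iodo-4-oxo-2-phenyl-4H-chromen-7-yl pivalate | CC(C)(C)C(=O)Oc1cc(O)c2c(=O)cc(-c3ccccc3)oc2c1I
F3 | step 4 | 8-iodo-5-methoxy-4-oxo-2-phenyl-4H-chromen-7-yl pivalate | CC(C)(C)C(=O)Oc1cc(OC)c2c(=O)cc(-c3ccccc3)oc2c1I
F4 | step 6 | racemic 2-[7-(2,2-dimethylpropanoyloxy)-5-methoxy-4-oxo-2-phenyl-4H-chromen-8-yl]-1-methylpiperidin-1-ium iodide | CC(C)(C)C(=O)Oc1cc(OC)c2c(=O)cc(-c3ccccc3)oc2c1C4CCCC[NH+]4C.[I-]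
F5 | step 6 | racemic 5-methoxy-8-(1-methylpiperidin-2-yl)-4-oxo-2-phenyl-4H-chromen-7-yl pivalate | CC(C)(C)C(=O)Oc1cc(OC)c2c(=O)cc(-c3ccccc3)oc2c1C4CCCCN4C
F6 | step 6 | 5-methoxy-8-[(2S)-1-methylpiperidin-2-yl]-4-oxo-2-phenyl-4H-chromen-7-yl pivalate | CC(C)(C)C(=O)Oc1cc(OC)c2c(=O)cc(-c3ccccc3)oc2c1[C@@H]4CCCCN4C
F7 | step 5 | 5,7-dihydroxy-2-phenyl-8-(pyridin-2-yl)-4H-chromen-4-one | Oc1cc(O)c2c(=O)cc(-c3ccccc3)oc2c1-c4ccccn4
F8 | step 5 | 7-(benzyloxy)-5-hydroxy-2-phenyl-8-(pyridin-2-yl)-4H-chromen-4-one | O(Cc1ccccc1)c2cc(O)c3c(=O)cc(-c4ccccc4)oc3c2-c5ccccn5
F9 | step 5 | 2-[7-(benzyloxy)-5-methoxy-4-oxo-2-phenyl-4H-chromen-8-yl]-1-methylpyridin-1-ium iodide | O(Cc1ccccc1)c2cc(OC)c3c(=O)cc(-c4ccccc4)oc3c2-c5cccc[n+]5C.[I-]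
F10 | step 5 | (2R)-2-[7-(benzyloxy)-5-methoxy-4-oxo-2-phenyl-4H-chromen-8-yl]-1-methylpiperidin-1-ium iodide | O(Cc1ccccc1)c2cc(OC)c3c(=O)cc(-c4ccccc4)oc3c2[C@H]5CCCC[NH+]5C.[I-]
F11 | step 5 | 7-(benzyloxy)-5-methoxy-8-[(2R)-1-methylpiperidin-2-yl]-2-phenyl-4H-chromen-4-one | O(Cc1ccccc1)c2cc(OC)c3c(=O)cc(-c4ccccc4)oc3c2[C@H]5CCCCN5C
F12 | step 3 | 2-(2,6-dimethoxyphenyl)pyridine | COc1cccc(OC)c1-c2ccccn2
F13 | step 3 | 2-(pyridin-2-yl)benzene-1,3-diol | Oc1cccc(O)c1-c2ccccn2
F14 | step 3 | 1-[2,4-dihydroxy-3-(pyridin-2-yl)phenyl]ethan-1-one | CC(=O)c1ccc(O)c(-c2ccccn2)c1O
F15 | step 3 | 1-[2,4-dihydroxy-3-(pyridin-2-yl)phenyl]-3-phenylpropane-1,3-dione | O=C(CC(=O)c1ccccc1)c2ccc(O)c(-c3ccccn3)c2O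
F16 | step 3 | 7-hydroxy-2-phenyl-8-(pyridin-2-yl)-4H-chromen-4-one | Oc1ccc2c(=O)cc(-c3ccccc3)oc2c1-c4ccccn4
A1 | alternative 1 | methyl (R)-2-(2,6-dihydroxy-4-methoxyphenyl)piperidine-1-carboxylate | COc1cc(O)c([C@H]2CCCCN2C(=O)OC)c(O)c1
A2 | alternative 1 | methyl N-[5-(2,6-dihydroxy-4-methoxyphenyl)pent-4-en-1-yl]carbamate (E/Z mixture) | COC(=O)NCCCC=Cc1c(O)cc(OC)cc1O
A3 | alternative 2 | (R)-4-allyl-5-(benzyloxy)-7-methoxy-3,4-dihydro-1,2,3-benzoxathiazine 2,2-dioxide | COc1cc(OCc2ccccc2)c2c(c1)OS(=O)(=O)N[C@@H]2CC=C
A4 | alternative 3 | (R)-2-(2,6-dihydroxy-4-methoxyphenyl)-1-methylpiperidine | COc1cc(O)c([C@H]2CCCCN2C)c(O)c1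
A5 | alternative 3 | racemic 2-(2,6-dihydroxy-4-methoxyphenyl)-1-methylpiperidine | COc1cc(O)c(C2CCCCN2C)c(O)c1
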